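**Remarks.** Methyl 2-(2-hydroxyphenyl)acetate (1) is assumed to be a catalogue compound; from the free acid, one acid-catalysed esterification would precede step 1. Positions are cited in benzofuran numbering throughout, also for open-chain precursors (the carbinol carbon of 10 is C2, its ester-bearing carbon is C3); systematic names keep their own locants.

## Analysis of the target

Target 18 is a 2,3-dihydrobenzofuran: benzo ring A fused to dihydrofuran ring B, with a 3,4-dihydroxyphenyl group on C2, a methyl ester on C3, a free hydroxyl on C7 and an (E)-methyl propenoate chain on C5. The only stereocentres are C2 and C3, both R, and the aryl group and the ester lie on opposite faces of ring B (trans), which is also the more stable arrangement. C3–H is benzylic and α to the ester, so base can epimerise it or, through the ester enolate, expel the O1 phenoxide and open ring B, which would erase C2 as well. O1–C2 is a benzylic ether para to an oxygenated carbon and can ionise under strong acid. The catechol and the C7 phenol are easily oxidised, and the enoate is reducible and a Michael acceptor, which rules out hydrogenolysis and strong nucleophiles late in the route. The difficulty is therefore twofold: both stereocentres sit in a ring that can open from either side, and ring A carries three different substituents (O1, OH, alkenyl) in a fixed pattern around C3a. The strategy rests on the contiguous row C3a–C7a–C7 of ring A, in which C7a bears O1 and C7 bears the hydroxyl. Two neighbouring C–O bonds beside the carbon substituent are what remains when an oxygen nucleophile tethered to C3a adds to C7a of a C7–C7a aryne and an oxygen electrophile equivalent is then delivered to C7.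

## Retrosynthetic reasoning

**18 from 17.** The two O–benzyl bonds of the catechol are cut last. The catechol must be masked through enolate, organomagnesium and palladium chemistry, and benzyl ethers tolerate all of it. The forward step has to remove them without hydrogen, because the enoate of 17 would be reduced, so a Lewis acid with a cation scavenger is planned.

**17 from 15 and 16.** The C5–vinyl bond is cut. The enoate cannot coexist with the organomagnesium chemistry of the ring closure, so C5 carries bromine up to 15. That bromine is para to the phenol oxygen of the starting arylacetate and is installed by the most reliable of aromatic substitutions. The forward reaction is a Heck coupling of 15 with acrylate 16 and must leave the C3–H and the free C7 phenol alone.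

**15 from 10 (key disconnection).** Both oxygen–carbon bonds on ring A are cut: O1–C7a and C7–OH. This leads back to the open-chain β-hydroxy ester 10, in which C7 carries iodine and C7a an arenesulfonate, the pair needed to release a C7–C7a aryne after iodine–magnesium exchange (11, then 12). The cut is made here because it takes both stereocentres out of the ring-forming event. No bond to C2 or C3 is made or broken, and the carbinol oxygen of 10 becomes O1. Because the alkoxide hangs from C3a it can reach only C7a, so the metal ends at C7 (13), where a borate ester (14) and an oxidant turn it into the hydroxyl. One operation thus closes ring B and completes the oxygenation of ring A.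

**10 from 9.** The carbinol C–H bond is cut. Keto ester 9 has a C3–H flanked by an aryl group, a ketone and an ester, so its two enantiomers interconvert quickly. A chiral ruthenium transfer-hydrogenation catalyst can then set C2 and C3 together by dynamic kinetic resolution. The forward step must give the syn (2R,3R) isomer, which maps onto the trans ring.

**9 from 5 and 7.** The C2–C3 bond is cut as a Claisen-type acylation of the lithium enolate 8 of arylacetate 5 by acid chloride 7, itself one step from acid 6. This joins the two aromatic halves in a single C–C bond formation and places the ketone oxygen that will become O1.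

**5 from 1.** The S–O bond of the sulfonate (from 3 and sulfonyl chloride 4), then C7–I (3 from 2) and C5–Br (2 from 1) are cut. The phenol oxygen of 1 directs bromine para and iodine ortho, and then serves as the anchor of the leaving group. It does not appear in 18, since it leaves with the sulfonate.

## Alternatives that were turned down

**Alternative 1:** Ring A is taken apart at C3a–C4 and C7–C7a, so ring B is kept as a preformed trans lactone and the benzene ring is grown onto it.
- Forward step: the silyl ketene acetal methyl (2R,3R)-2-[3,4-bis(benzyloxy)phenyl]-5-[(tert-butyldimethylsilyl)oxy]-2,3-dihydrofuran-3-carboxylate A2 would act as an electron-rich dienophile towards the bromopyrone methyl (E)-3-(3-bromo-2-oxo-2H-pyran-5-yl)prop-2-enoate A3. C3a bonds to pyrone C6 and C7a to pyrone C3. Decarboxylative cycloreversion and loss of the silyloxy group from C7a would aromatise the adduct to the 7-bromo compound A1.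
- For it: the plan is convergent, the enoate arrives with the diene so no late palladium coupling is needed, and both stereocentres sit in a lactone whose trans form is the stable one.
- Against it: A1 carries bromine, not oxygen, at C7. A separate C–Br to C–OH conversion is still needed on a compound that already holds the enoate, two esters and the base-sensitive C3–H. A2 must be made by enolising the lactone CH2 while the neighbouring C3–H is also acidic and its enolate can expel O1. The ketene acetal can add in Michael fashion to the enoate of A3 instead of across the diene. The aromatisation needs heat, and both partners need several steps of their own.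
- Comparison: on convergence and on avoiding the Heck step this plan is the stronger one. The chosen route offers instead the C7 oxygen in the ring-forming operation itself, no enolate formed next to the stereocentres after they are set, and building blocks reached in one to three simple steps.

**Alternative 2:** The C3–C3a bond is disconnected, ring B being derived by contraction of the six-membered ring of a flavanone.
- Forward step: (2R)-8-acetoxy-6-bromo-2-(3,4-diacetoxyphenyl)chroman-4-one A5 would be treated with a trivalent iodine diacetate and a mineral acid in an orthoformate solvent. The enol ether is attacked at C3 by iodine, ring A migrates from the carbonyl carbon to C3, and the former carbonyl carbon is released as the methyl ester, giving triacetate A4.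
- For it: this oxidative 1,2-aryl shift is an established reaction of flavanones and gives the trans 2-aryl-3-carboxylate directly. The ester carbon needs no separate step, and acetates come off at the end under much milder conditions than benzyl ethers. On precedent and on the final deprotection it is stronger than the chosen plan.
- Against it: C2 of A5 is β to the ketone. The acidic medium needed to form the enol ether promotes ring opening by retro-oxa-Michael reaction and reclosure, which racemises the very centre meant to carry the absolute configuration into A4. The migrating ring A is deactivated by its acetoxy and bromo groups, so dehydrogenation and migration of the C2 aryl group compete. Enantiopure A5 of the (2R) series needs its own multi-step asymmetric synthesis, and the Heck reaction still follows.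
- Comparison: the step count would be no shorter. The chosen route gives up the precedent, but it fixes both stereocentres in one catalytic step on 9 and closes ring B without acid and without making or breaking a bond at C2 or C3.

**Alternative 3:** Only O1–C2 is disconnected, with C2 as a quinone methide carbon.
- Forward step: a silver oxidant would convert the free catechol of methyl (2S)-2-{3-(benzyloxy)-2-hydroxy-5-[(E)-3-methoxy-3-oxoprop-1-enyl]phenyl}-3-(3,4-dihydroxyphenyl)propanoate A7 into its ortho-quinone, which tautomerises to the para-quinone methide. The ring A phenol adds to the methide carbon, closing ring B trans to the ester and restoring the catechol in A6.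
- For it: it is the shortest plan and follows the likely biogenesis. Only C3 has to be set beforehand, the enoate is already in place, the catechol needs no protection and only one benzyl group remains. On step economy and on precedent for the ring closure it is stronger than the chosen plan.
- Against it: A7 and A6 contain the same catechol, so the product is as oxidisable as the substrate and over-oxidation is built in. In the quinone methide, C3–H is α to the ester and allylic to the methide, and a proton shift that moves the double bond into conjugation with the ester destroys the only stereocentre. The ring A phenol next to a benzyloxy group is itself oxidisable. Enantioselective access to A7 is awkward, because hydrogenation of a diarylacrylate precursor would also reduce the enoate.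
- Comparison: the chosen route is longer, but it closes ring B without an oxidant and with no cationic or quinoid centre next to a stereocentre.

Key step: step 7

## Route

Step 1
Reactants: 1 methyl 2-(2-hydroxyphenyl)acetate
Product: 2 methyl 2-(5-bromo-2-hydroxyphenyl)acetate
Conditions: NBS (1.0 equiv), MeCN, 0 °C → rt
Reagents that add atoms: N-bromosuccinimide, O=C1CCC(=O)N1Br
Why: Electrophilic aromatic bromination; the free phenol directs para, which is the future C5, and the polar, non-radical medium leaves the benzylic CH2 alone.

Step 2
Reactants: 2 methyl 2-(5-bromo-2-hydroxyphenyl)acetate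
Product: 3 methyl 2-(5-bromo-2-hydroxy-3-iodophenyl)acetate
Conditions: NIS (1.1 equiv), TsOH·H2O (10 mol%), MeCN, rt, dark
Reagents that add atoms: N-iodosuccinimide, O=C1CCC(=O)N1I
Why: Acid-promoted electrophilic iodination; with the para position blocked, the only activated site left is ortho to the phenol, the future C7.

Step 3
Reactants: 3 methyl 2-(5-bromo-2-hydroxy-3-iodophenyl)acetate; 4 4-chlorobenzenesulfonyl chloride
Product: 5 methyl 2-[5-bromo-2-{[(4-chlorophenyl)sulfonyl]oxy}-3-iodophenyl]acetate
Conditions: Et3N (2 equiv), DMAP (5 mol%), CH2Cl2, 0 °C → rt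
Reagents that add atoms: none
Why: O-Sulfonylation of the phenol under nucleophilic catalysis; the 4-chlorobenzenesulfonate is a leaving group that stays on an ortho-magnesiated arene at −78 °C and departs on warming, and it is inert to the enolate and transfer-hydrogenation steps.

Step 4
Reactants: 6 3,4-bis(benzyloxy)benzoic acid
Product: 7 3,4-bis(benzyloxy)benzoyl chloride
Conditions: (COCl)2 (1.5 equiv), DMF (cat.), CH2Cl2, 0 °C → rt; concentrate, use crude
Reagents that add atoms: oxalyl chloride, O=C(Cl)C(=O)Cl
Why: Acid chloride formation through chloroiminium activation; aryl benzyl ethers are stable to these conditions.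

Step 5
Reactants: 5 methyl 2-[5-bromo-2-{[(4-chlorophenyl)sulfonyl]oxy}-3-iodophenyl]acetate; 7 3,4-bis(benzyloxy)benzoyl chloride
Product: 9 methyl 3-[3,4-bis(benzyloxy)phenyl]-2-[5-bromo-2-{[(4-chlorophenyl)sulfonyl]oxy}-3-iodophenyl]-3-oxopropanoate (racemic at C2 of the propanoate), via lithium enolate 8 (not isolated)
Conditions: LiN(SiMe3)2 (2.1 equiv), THF, −78 °C; then 7 (1.0 equiv), −78 → −40 °C; AcOH quench
Reagents that add atoms: lithium bis(trimethylsilyl)amide, [Li]N([Si](C)(C)C)[Si](C)(C)C (its lithium is held only in the unisolated enolate 8)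
Why: Crossed Claisen-type C-acylation of ester enolate 8; the second equivalent of base converts the more acidic β-keto ester into its enolate and stops further acylation. Attack of the enolate carbon on the ortho sulfonate sulfur would be endocyclic and cannot reach an in-line geometry, so the sulfonate should survive at low temperature.

Step 6
Reactants: 9 methyl 3-[3,4-bis(benzyloxy)phenyl]-2-[5-bromo-2-{[(4-chlorophenyl)sulfonyl]oxy}-3-iodophenyl]-3-oxopropanoate
Product: 10 methyl (2R,3R)-3-[3,4-bis(benzyloxy)phenyl]-2-[5-bromo-2-{[(4-chlorophenyl)sulfonyl]oxy}-3-iodophenyl]-3-hydroxypropanoate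
Conditions: RuCl[(R,R)-TsDPEN](p-cymene) (2 mol%; TsDPEN = N-tosyl-1,2-diphenylethylenediamine), HCO2H/Et3N (5:2), DMF, 35 °C
Reagents that add atoms: none
Why: Asymmetric transfer hydrogenation with dynamic kinetic resolution; the triply activated C–H of 9 epimerises through the enol in the amine/formic acid medium while the chiral ruthenium hydride reduces one enantiomer faster. The (R,R) ligand is expected, as with simple aryl ketones, to deliver hydride to the face that gives the R carbinol, and hydride should approach anti to the bulky α-aryl group (Felkin-type), which gives the syn (2R,3R) isomer.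

Step 7
Reactants: 10 methyl (2R,3R)-3-[3,4-bis(benzyloxy)phenyl]-2-[5-bromo-2-{[(4-chlorophenyl)sulfonyl]oxy}-3-iodophenyl]-3-hydroxypropanoate
Product: 15 methyl (2R,3R)-2-[3,4-bis(benzyloxy)phenyl]-5-bromo-7-hydroxy-2,3-dihydrobenzofuran-3-carboxylate, via magnesiated sulfonate 11 (not isolated), via aryne alkoxide 12 (not isolated), via arylmagnesium 13 (not isolated), via dimethyl boronate 14 (not isolated)
Conditions: i-PrMgCl (1.0 equiv, then 1.1 equiv), THF, −78 °C, then → −20 °C; B(OMe)3 (3 equiv), −78 → 0 °C; NaBO3·4H2O, THF/H2O, rt
Reagents that add atoms: isopropylmagnesium chloride, CC(C)[Mg]Cl (magnesium and chlorine held only in 11–13); trimethyl borate, COB(OC)OC (boron and methoxy groups held only in 14); sodium perborate tetrahydrate, [Na+].[O-]OB=O.O.O.O.O (source of the C7 oxygen of 15)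
Why: Proposed new method: the first equivalent of i-PrMgCl turns the carbinol into its chloromagnesium alkoxide and the second exchanges the C7 iodide at −78 °C, where exchange at the C5 bromide and addition to the esters are slow, to give 11, which on warming expels the ortho 4-chlorobenzenesulfonate and becomes the C7–C7a aryne 12. The alkoxide, held on C3a through C3 and C2, adds to C7a by a 5-exo-dig attack on the in-plane π bond, which forms O1–C7a, closes ring B and leaves the charge at C7 as arylmagnesium 13. B(OMe)3 captures 13 as boronate 14, and perborate oxidises the C–B bond, by 1,2-shift of the aryl carbon from boron to oxygen, to the C7 phenol of 15. The closest known reaction types are intramolecular additions of alkoxides to arynes that give dihydrobenzofurans and chromans, and aryne generation from 2-iodoaryl sulfonates by iodine–magnesium exchange followed by addition of a magnesium nucleophile and electrophilic capture of the new arylmagnesium; their union on a tethered magnesium aldolate with borate capture is the untested part. No stereocentre is created: no bond to C2 or C3 is broken and the carbinol oxygen of 10 becomes O1, so the syn (2R,3R) array of 10 maps onto the trans (2R,3R) ring. The regiochemistry of both C–O bonds is fixed by the tether, because the alkoxide can reach only C7a (attack at C7 would need a bridged ring) and the metal therefore ends at C7. The step needs ring closure to outrun retro-aldol cleavage of the magnesium aldolate and proton transfer from the acidic C3–H, which the low temperature, the short intramolecular path and the cold borate quench are meant to secure.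

Step 8
Reactants: 15 methyl (2R,3R)-2-[3,4-bis(benzyloxy)phenyl]-5-bromo-7-hydroxy-2,3-dihydrobenzofuran-3-carboxylate; 16 methyl acrylate
Product: 17 methyl (2R,3R)-2-[3,4-bis(benzyloxy)phenyl]-7-hydroxy-5-[(E)-3-methoxy-3-oxoprop-1-enyl]-2,3-dihydrobenzofuran-3-carboxylate
Conditions: Pd(OAc)2 (5 mol%), P(o-tol)3 (12 mol%), Et3N (3 equiv), DMF, 90 °C
Reagents that add atoms: none
Why: Heck reaction; oxidative addition of zerovalent palladium into the C5–Br bond, syn insertion of the acrylate and syn β-hydride elimination should give the E enoate, and bromophenols couple under these conditions without protection. The weak amine base is not expected to disturb the trans C2/C3 arrangement, which is the thermodynamically preferred one.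

Step 9
Reactants: 17 methyl (2R,3R)-2-[3,4-bis(benzyloxy)phenyl]-7-hydroxy-5-[(E)-3-methoxy-3-oxoprop-1-enyl]-2,3-dihydrobenzofuran-3-carboxylate
Product: 18 methyl (2R,3R)-2-(3,4-dihydroxyphenyl)-7-hydroxy-5-[(E)-3-methoxy-3-oxoprop-1-enyl]-2,3-dihydrobenzofuran-3-carboxylate
Conditions: BCl3 (6 equiv), C6HMe5 (8 equiv), CH2Cl2, −78 °C; then MeOH, −78 °C → rt
Reagents that add atoms: none
Why: Lewis-acid debenzylation with a non-basic cation scavenger; BCl3 ionises the aryl benzyl ethers at −78 °C and pentamethylbenzene traps the benzyl cations by Friedel–Crafts alkylation, so the esters and the enoate should survive. Hydrogenolysis is avoided because it would saturate the enoate.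

## Compound list

1 | methyl 2-(2-hydroxyphenyl)acetate | COC(=O)Cc1ccccc1O | starting material
2 | methyl 2-(5-bromo-2-hydroxyphenyl)acetate | COC(=O)Cc1cc(Br)ccc1O | intermediate
3 | methyl 2-(5-bromo-2-hydroxy-3-iodophenyl)acetate | COC(=O)Cc1cc(Br)cc(I)c1O | intermediate
4 | 4-chlorobenzenesulfonyl chloride | O=S(=O)(Cl)c1ccc(Cl)cc1 | starting material
5 | methyl 2-[5-bromo-2-{[(4-chlorophenyl)sulfonyl]oxy}-3-iodophenyl]acetate | COC(=O)Cc1cc(Br)cc(I)c1OS(=O)(=O)c1ccc(Cl)cc1 | intermediate
6 | 3,4-bis(benzyloxy)benzoic acid | OC(=O)c1ccc(OCc2ccccc2)c(OCc2ccccc2)c1 | starting material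
7 | 3,4-bis(benzyloxy)benzoyl chloride | ClC(=O)c1ccc(OCc2ccccc2)c(OCc2ccccc2)c1 | intermediate
8 | lithium enolate of 5 (not isolated) | COC(O[Li])=Cc1cc(Br)cc(I)c1OS(=O)(=O)c1ccc(Cl)cc1 | intermediate
9 | methyl 3-[3,4-bis(benzyloxy)phenyl]-2-[5-bromo-2-{[(4-chlorophenyl)sulfonyl]oxy}-3-iodophenyl]-3-oxopropanoate (racemic) | COC(=O)C(c1cc(Br)cc(I)c1OS(=O)(=O)c1ccc(Cl)cc1)C(=O)c1ccc(OCc2ccccc2)c(OCc2ccccc2)c1 | intermediate
10 | methyl (2R,3R)-3-[3,4-bis(benzyloxy)phenyl]-2-[5-bromo-2-{[(4-chlorophenyl)sulfonyl]oxy}-3-iodophenyl]-3-hydroxypropanoate | Brc1cc(I)c(OS(=O)(=O)c2ccc(Cl)cc2)c(c1)[C@@H](C(=O)OC)[C@H](c1ccc(OCc2ccccc2)c(OCc2ccccc2)c1)O | intermediate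
11 | chloromagnesium alkoxide of 10 with chloromagnesium in place of iodine (not isolated) | Brc1cc([Mg]Cl)c(OS(=O)(=O)c2ccc(Cl)cc2)c(c1)[C@@H](C(=O)OC)[C@H](c1ccc(OCc2ccccc2)c(OCc2ccccc2)c1)O[Mg]Cl | intermediate
12 | chloromagnesium alkoxide of methyl (2R,3R)-3-[3,4-bis(benzyloxy)phenyl]-2-(5-bromo-2,3-didehydrophenyl)-3-hydroxypropanoate, the C7–C7a aryne (not isolated) | BrC1=CC#CC(=C1)[C@@H](C(=O)OC)[C@H](c1ccc(OCc2ccccc2)c(OCc2ccccc2)c1)O[Mg]Cl | intermediate
13 | methyl (2R,3R)-2-[3,4-bis(benzyloxy)phenyl]-5-bromo-7-(chloromagnesio)-2,3-dihydrobenzofuran-3-carboxylate (not isolated) | Brc1cc([Mg]Cl)c2c(c1)[C@@H](C(=O)OC)[C@H](c1ccc(OCc3ccccc3)c(OCc3ccccc3)c1)O2 | intermediate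
14 | methyl (2R,3R)-2-[3,4-bis(benzyloxy)phenyl]-5-bromo-7-(dimethoxyboranyl)-2,3-dihydrobenzofuran-3-carboxylate (not isolated) | Brc1cc(B(OC)OC)c2c(c1)[C@@H](C(=O)OC)[C@H](c1ccc(OCc3ccccc3)c(OCc3ccccc3)c1)O2 | intermediate
15 | methyl (2R,3R)-2-[3,4-bis(benzyloxy)phenyl]-5-bromo-7-hydroxy-2,3-dihydrobenzofuran-3-carboxylate | Brc1cc(O)c2c(c1)[C@@H](C(=O)OC)[C@H](c1ccc(OCc3ccccc3)c(OCc3ccccc3)c1)O2 | intermediate
16 | methyl acrylate | C=CC(=O)OC | starting material
17 | methyl (2R,3R)-2-[3,4-bis(benzyloxy)phenyl]-7-hydroxy-5-[(E)-3-methoxy-3-oxoprop-1-enyl]-2,3-dihydrobenzofuran-3-carboxylate | COC(=O)/C=C/c1cc(O)c2c(c1)[C@@H](C(=O)OC)[C@H](c1ccc(OCc3ccccc3)c(OCc3ccccc3)c1)O2 | intermediate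
18 | methyl (2R,3R)-2-(3,4-dihydroxyphenyl)-7-hydroxy-5-[(E)-3-methoxy-3-oxoprop-1-enyl]-2,3-dihydrobenzofuran-3-carboxylate | COC(=O)/C=C/c1cc(O)c2c(c1)[C@@H](C(=O)OC)[C@H](c1ccc(O)c(O)c1)O2 | target

## Step count and least certain steps

Total step count: 9. Longest linear sequence: 8 steps (1 → 2 → 3 → 5 → 9 → 10 → 15 → 17 → 18); the side branch 6 → 7 is one step.

**Step 7 (key step, new method).**
- What may go wrong: retro-aldol fragmentation of the magnesium aldolate while the mixture warms to the temperature at which the sulfonate leaves. The anion released would be a stabilised arylacetate enolate, so this aldolate is more fragile than a simple one. A second risk is proton transfer from C3–H to the arylmagnesium centres of 11 or 13, which would quench the metal without oxygenation and open a path to β-elimination of O1. Interception of the aryne by excess exchange reagent is a third.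
- Fallback, by known chemistry, from 3 to 15: ring B is closed through O1–C2 and the C7 oxygen is made from the iodide. The phenol of 3 is masked with chloromethyl methyl ether and i-Pr2NEt to give methyl 2-[5-bromo-3-iodo-2-(methoxymethoxy)phenyl]acetate F1. Acylation with 7 under the conditions of step 5 should give methyl 3-[3,4-bis(benzyloxy)phenyl]-2-[5-bromo-3-iodo-2-(methoxymethoxy)phenyl]-3-oxopropanoate F2. The transfer hydrogenation of step 6 should give methyl (2R,3R)-3-[3,4-bis(benzyloxy)phenyl]-2-[5-bromo-3-iodo-2-(methoxymethoxy)phenyl]-3-hydroxypropanoate F3. Trifluoroacetic acid in CH2Cl2 at 0 °C then removes the acetal and ionises the electron-rich benzylic alcohol. The freed phenol captures the cation (5-exo) on the face away from the ester, so methyl (2R,3R)-2-[3,4-bis(benzyloxy)phenyl]-5-bromo-7-iodo-2,3-dihydrobenzofuran-3-carboxylate F4 is expected as the trans isomer, C3 being untouched and C2 reset under its control. Borylation at the more reactive C–I bond (PdCl2(dppf), bis(pinacolato)diboron, KOAc, DMSO, 60 °C) should give methyl (2R,3R)-2-[3,4-bis(benzyloxy)phenyl]-5-bromo-7-(4,4,5,5-tetramethyl-1,3,2-dioxaborolan-2-yl)-2,3-dihydrobenzofuran-3-carboxylate F5. Oxidation with NaBO3·4H2O in THF/H2O rejoins the route at 15.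

**Step 6.**
- What may go wrong: incomplete discrimination between the two interconverting enantiomers of 9 (erosion of the syn/anti ratio), slow hydride transfer to a ketone flanked by a heavily ortho-substituted aryl group, or a weakened enantioface preference because two aryl groups compete for the catalyst pocket. The sense of induction is argued by analogy and would have to be confirmed; the enantiomeric catalyst is the remedy if it proves opposite.
- Fallback, from 5 to 10: an Evans syn aldol. Hydrolysis of 5 (LiOH, THF/H2O, 0 °C) gives 2-[5-bromo-2-{[(4-chlorophenyl)sulfonyl]oxy}-3-iodophenyl]acetic acid F6. Its pivaloyl mixed anhydride (pivaloyl chloride, Et3N, LiCl, THF) acylates (R)-4-benzyloxazolidin-2-one to give (4R)-4-benzyl-3-{2-[5-bromo-2-{[(4-chlorophenyl)sulfonyl]oxy}-3-iodophenyl]acetyl}oxazolidin-2-one F7. The Z boron enolate (Bu2BOTf, i-Pr2NEt, CH2Cl2, −78 °C) adds to commercial 3,4-bis(benzyloxy)benzaldehyde through a closed chair transition state under control of the auxiliary, and should give (4R)-4-benzyl-3-[(2R,3R)-3-[3,4-bis(benzyloxy)phenyl]-2-[5-bromo-2-{[(4-chlorophenyl)sulfonyl]oxy}-3-iodophenyl]-3-hydroxypropanoyl]oxazolidin-2-one F8. Methanolysis with MeOMgBr in MeOH/CH2Cl2 at 0 °C removes the auxiliary and rejoins the route at 10.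

**Step 5.**
- What may go wrong: O-acylation of enolate 8 or of the product enolate, and transfer of the sulfonyl group from oxygen to the enolate carbon if the mixture warms.
- Fallback, from 5 to 9: enolate 8 is added at −78 °C to 3,4-bis(benzyloxy)benzaldehyde, which cannot O-acylate, to give methyl 3-[3,4-bis(benzyloxy)phenyl]-2-[5-bromo-2-{[(4-chlorophenyl)sulfonyl]oxy}-3-iodophenyl]-3-hydroxypropanoate as a mixture of stereoisomers F9. Oxidation with Dess–Martin periodinane (CH2Cl2, NaHCO3, rt) gives 9.

**Step 8.**
- What may go wrong: opening of ring B through the C3 ester enolate (retro-oxa-Michael) and reclosure at 90 °C in the presence of amine, which would erode the enantiomeric purity; or slow oxidative addition at the electron-rich C5–Br bond with decomposition of the catalyst.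
- Fallback, from 15 to 17: a base-free Stille coupling of 15 with methyl (E)-3-(tributylstannyl)prop-2-enoate (Pd(PPh3)4, CuI, DMF, 60 °C), in which the E alkene arrives preformed. No new intermediate is made (F0).

**Step 9.**
- What may go wrong: ionisation of the O1–C2 bond by the Lewis acid, since it is itself a benzylic aryl ether activated by the para oxygen, leading to ring opening, epimerisation at C2 or capture of the cation by the scavenger.
- Fallback, from 15 to 18: the benzyl groups are removed by hydrogenolysis before the alkene exists. Reductive carbonylation of 15 (Pd(OAc)2, di(1-adamantyl)-n-butylphosphine, CO/H2, N,N,N′,N′-tetramethylethylenediamine, toluene, 100 °C) gives methyl (2R,3R)-2-[3,4-bis(benzyloxy)phenyl]-5-formyl-7-hydroxy-2,3-dihydrobenzofuran-3-carboxylate F10. Hydrogenolysis (H2, palladium on carbon, EtOAc, rt) gives methyl (2R,3R)-2-(3,4-dihydroxyphenyl)-5-formyl-7-hydroxy-2,3-dihydrobenzofuran-3-carboxylate F11. A Wittig reaction with methyl (triphenylphosphoranylidene)acetate (THF, rt), which tolerates free phenols and gives the E enoate, leads to 18.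

## Further compounds

F1 | step 7 | methyl 2-[5-bromo-3-iodo-2-(methoxymethoxy)phenyl]acetate | COCOc1c(I)cc(Br)cc1CC(=O)OC
F2 | step 7 | methyl 3-[3,4-bis(benzyloxy)phenyl]-2-[5-bromo-3-iodo-2-(methoxymethoxy)phenyl]-3-oxopropanoate (racemic) | COCOc1c(I)cc(Br)cc1C(C(=O)OC)C(=O)c1ccc(OCc2ccccc2)c(OCc2ccccc2)c1
F3 | step 7 | methyl (2R,3R)-3-[3,4-bis(benzyloxy)phenyl]-2-[5-bromo-3-iodo-2-(methoxymethoxy)phenyl]-3-hydroxypropanoate | Brc1cc(I)c(OCOC)c(c1)[C@@H](C(=O)OC)[C@H](c1ccc(OCc2ccccc2)c(OCc2ccccc2)c1)O
F4 | step 7 | methyl (2R,3R)-2-[3,4-bis(benzyloxy)phenyl]-5-bromo-7-iodo-2,3-dihydrobenzofuran-3-carboxylate | Brc1cc(I)c2c(c1)[C@@H](C(=O)OC)[C@H](c1ccc(OCc3ccccc3)c(OCc3ccccc3)c1)O2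
F5 | step 7 | methyl (2R,3R)-2-[3,4-bis(benzyloxy)phenyl]-5-bromo-7-(4,4,5,5-tetramethyl-1,3,2-dioxaborolan-2-yl)-2,3-dihydrobenzofuran-3-carboxylate | Brc1cc(B3OC(C)(C)C(C)(C)O3)c2c(c1)[C@@H](C(=O)OC)[C@H](c1ccc(OCc3ccccc3)c(OCc3ccccc3)c1)O2
F6 | step 6 | 2-[5-bromo-2-{[(4-chlorophenyl)sulfonyl]oxy}-3-iodophenyl]acetic acid | OC(=O)Cc1cc(Br)cc(I)c1OS(=O)(=O)c1ccc(Cl)cc1
F7 | step 6 | (4R)-4-benzyl-3-{2-[5-bromo-2-{[(4-chlorophenyl)sulfonyl]oxy}-3-iodophenyl]acetyl}oxazolidin-2-one | O=C(Cc1cc(Br)cc(I)c1OS(=O)(=O)c1ccc(Cl)cc1)N1C(=O)OC[C@H]1Cc1ccccc1
F8 | step 6 | (4R)-4-benzyl-3-[(2R,3R)-3-[3,4-bis(benzyloxy)phenyl]-2-[5-bromo-2-{[(4-chlorophenyl)sulfonyl]oxy}-3-iodophenyl]-3-hydroxypropanoyl]oxazolidin-2-one | Brc1cc(I)c(OS(=O)(=O)c2ccc(Cl)cc2)c(c1)[C@@H](C(=O)N1C(=O)OC[C@H]1Cc1ccccc1)[C@H](c1ccc(OCc2ccccc2)c(OCc2ccccc2)c1)O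
F9 | step 5 | methyl 3-[3,4-bis(benzyloxy)phenyl]-2-[5-bromo-2-{[(4-chlorophenyl)sulfonyl]oxy}-3-iodophenyl]-3-hydroxypropanoate (mixture of stereoisomers) | COC(=O)C(c1cc(Br)cc(I)c1OS(=O)(=O)c1ccc(Cl)cc1)C(O)c1ccc(OCc2ccccc2)c(OCc2ccccc2)c1
F0 | step 8 | none | none
F10 | step 9 | methyl (2R,3R)-2-[3,4-bis(benzyloxy)phenyl]-5-formyl-7-hydroxy-2,3-dihydrobenzofuran-3-carboxylate | O=Cc1cc(O)c2c(c1)[C@@H](C(=O)OC)[C@H](c1ccc(OCc3ccccc3)c(OCc3ccccc3)c1)O2
F11 | step 9 | methyl (2R,3R)-2-(3,4-dihydroxyphenyl)-5-formyl-7-hydroxy-2,3-dihydrobenzofuran-3-carboxylate | O=Cc1cc(O)c2c(c1)[C@@H](C(=O)OC)[C@H](c1ccc(O)c(O)c1)O2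
A1 | alternative 1 | methyl (2R,3R)-2-[3,4-bis(benzyloxy)phenyl]-7-bromo-5-[(E)-3-methoxy-3-oxoprop-1-enyl]-2,3-dihydrobenzofuran-3-carboxylate | COC(=O)/C=C/c1cc(Br)c2c(c1)[C@@H](C(=O)OC)[C@H](c1ccc(OCc3ccccc3)c(OCc3ccccc3)c1)O2
A2 | alternative 1 | methyl (2R,3R)-2-[3,4-bis(benzyloxy)phenyl]-5-[(tert-butyldimethylsilyl)oxy]-2,3-dihydrofuran-3-carboxylate | CC(C)(C)[Si](C)(C)OC1=C[C@@H](C(=O)OC)[C@H](c2ccc(OCc3ccccc3)c(OCc3ccccc3)c2)O1
A3 | alternative 1 | methyl (E)-3-(3-bromo-2-oxo-2H-pyran-5-yl)prop-2-enoate | COC(=O)/C=C/C1=COC(=O)C(Br)=C1
A4 | alternative 2 | methyl (2R,3R)-7-acetoxy-5-bromo-2-(3,4-diacetoxyphenyl)-2,3-dihydrobenzofuran-3-carboxylate | Brc1cc(OC(C)=O)c2c(c1)[C@@H](C(=O)OC)[C@H](c1ccc(OC(C)=O)c(OC(C)=O)c1)O2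
A5 | alternative 2 | (2R)-8-acetoxy-6-bromo-2-(3,4-diacetoxyphenyl)chroman-4-one | CC(=O)Oc1ccc(cc1OC(C)=O)[C@H]1CC(=O)c2cc(Br)cc(OC(C)=O)c2O1
A6 | alternative 3 | methyl (2R,3R)-7-(benzyloxy)-2-(3,4-dihydroxyphenyl)-5-[(E)-3-methoxy-3-oxoprop-1-enyl]-2,3-dihydrobenzofuran-3-carboxylate | COC(=O)/C=C/c1cc(OCc3ccccc3)c2c(c1)[C@@H](C(=O)OC)[C@H](c1ccc(O)c(O)c1)O2
A7 | alternative 3 | methyl (2S)-2-{3-(benzyloxy)-2-hydroxy-5-[(E)-3-methoxy-3-oxoprop-1-enyl]phenyl}-3-(3,4-dihydroxyphenyl)propanoate | COC(=O)/C=C/c1cc(OCc2ccccc2)c(O)c(c1)[C@@H](C(=O)OC)Cc1ccc(O)c(O)c1
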